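**Retrosynthetic overview**

1. Target 21 ⇐ desilylation ⇐ Lindlar semi-hydrogenation of the 22-membered cycloalkyne 19 (C6≡C7 is the masked Z-alkene). Ring A (the 1,3,5-trisubstituted phenol ring) and ring B (the 3,5-dihydroxy-4-aryloxyphenyl ring) are bought as arenes, so the macrocycle is the only ring formed, in step 10.
2. 19 ⇐ closure of the saturated C3–C4 bond of open-chain 17 by one-pot hydroboration and intramolecular alkyl–alkyl Suzuki–Miyaura coupling, which leaves nothing to remove afterwards.
3. Enabling feature: C3 is the end carbon of the three-carbon arm C1–C2–C3 on ring A, so it can be carried as the =CH2 end of an allyl group, where 9-BBN places boron. C4 is a primary carbon two atoms from the C6≡C7 alkyne, so it can be an unhindered bromide. The diaryl ether oxygen joining ring A (1,3-bridged) and ring B (1,4-bridged) is the hinge that folds the two chain ends towards each other.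
4. 17 ⇐ (R)-C14 carbinol by Corey–Bakshi–Shibata reduction of an aryl ketone ⇐ ring B nitrile plus a C4–C13 Grignard reagent (from a butynyl THP ether and 1,6-dibromohexane); allyl group by Stille coupling; diaryl ether by Chan–Lam coupling.

Key step: step 10

Remarks: chain carbons are numbered C1 (benzylic CH2 on ring A) to C14 (carbinol carbon on ring B), so the alkene is C6=C7. The configuration written at C14 corresponds to (R). THP acetals are used as racemates because the acetal carbon is removed. Ar* = 4-{3-allyl-5-[(triisopropylsilyl)oxy]phenoxy}-3,5-bis[(triisopropylsilyl)oxy]phenyl.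

**Route**

Step 1
Reactants: 1 4-hydroxy-3,5-dimethoxybenzonitrile; 2 (3-bromo-5-methoxyphenyl)boronic acid
Product: 3 4-(3-bromo-5-methoxyphenoxy)-3,5-dimethoxybenzonitrile
Conditions: Cu(OAc)2 (1 equiv, reoxidised by air), pyridine, 4 Å molecular sieves, CH2Cl2, air, rt
Reagents that add atoms: none
Why: Chan–Lam oxidative C–O coupling joins the phenol oxygen to the boron-bearing carbon at room temperature, accepts a doubly ortho-substituted phenol and should leave the aryl bromide untouched because no zerovalent metal is present.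

Step 2
Reactants: 3 4-(3-bromo-5-methoxyphenoxy)-3,5-dimethoxybenzonitrile
Product: 4 4-(3-bromo-5-hydroxyphenoxy)-3,5-dihydroxybenzonitrile
Conditions: BBr3, CH2Cl2, −78 °C to rt; then H2O
Reagents that add atoms: none
Why: Lewis-acid demethylation of aryl methyl ethers with BBr3 should cleave the three O–CH3 bonds, while the diaryl ether, nitrile and aryl bromide offer no alkyl group for bromide to attack and should persist.

Step 3
Reactants: 4 4-(3-bromo-5-hydroxyphenoxy)-3,5-dihydroxybenzonitrile
Product: 5 4-{3-bromo-5-[(triisopropylsilyl)oxy]phenoxy}-3,5-bis[(triisopropylsilyl)oxy]benzonitrile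
Conditions: TIPSOTf, 2,6-lutidine, CH2Cl2, 0 °C to rt
Reagents that add atoms: triisopropylsilyl triflate, CC(C)[Si](C(C)C)(C(C)C)OS(=O)(=O)C(F)(F)F
Why: O-silylation of phenols with a silyl triflate is reactive enough for the two hydroxyls flanking the diaryl ether oxygen, and aryl TIPS ethers should resist Grignard reagents, phosphate base and dilute acid yet fall to fluoride at the end.

Step 4
Reactants: 5 4-{3-bromo-5-[(triisopropylsilyl)oxy]phenoxy}-3,5-bis[(triisopropylsilyl)oxy]benzonitrile; 6 allyltributylstannane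
Product: 7 4-{3-allyl-5-[(triisopropylsilyl)oxy]phenoxy}-3,5-bis[(triisopropylsilyl)oxy]benzonitrile
Conditions: Pd(PPh3)4 (5 mol%), toluene, 100 °C
Reagents that add atoms: none
Why: Migita–Kosugi–Stille coupling at the only C–Br bond installs the allyl group (C1–C3) under neutral conditions that should spare the silyl ethers and the nitrile.

Step 5
Reactants: 8 2-(but-3-yn-1-yloxy)oxane; 9 1,6-dibromohexane
Product: 11 2-[(10-bromodec-3-yn-1-yl)oxy]oxane, via lithium acetylide 10 (not isolated)
Conditions: n-BuLi, THF, −78 °C; then 9 (4 equiv), DMPU, −78 °C to rt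
Reagents that add atoms: none
Why: SN2 alkylation of a lithium acetylide by a primary bromide builds C4–C13, and the excess of the symmetric dibromide should hold double alkylation down.

Step 6
Reactants: 7 4-{3-allyl-5-[(triisopropylsilyl)oxy]phenoxy}-3,5-bis[(triisopropylsilyl)oxy]benzonitrile; 11 2-[(10-bromodec-3-yn-1-yl)oxy]oxane
Product: 14 11-hydroxy-1-Ar*-undec-8-yn-1-one, via Grignard reagent 12 (not isolated), via magnesium ketimine 13 (not isolated)
Conditions: 11 (1.5 equiv), Mg, THF, 40 °C; then 7, CuBr·SMe2 (5 mol%), THF, 60 °C; then 2 M aq HCl, THF, rt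
Reagents that add atoms: water, O
Why: Grignard addition to an aryl nitrile stops at the N-magnesio ketimine, and the acidic aqueous work-up should hydrolyse it to the aryl ketone (C14) and cleave the THP acetal in the same operation while aryl TIPS ethers withstand dilute acid.

Step 7
Reactants: 14 11-hydroxy-1-Ar*-undec-8-yn-1-one
Product: 15 11-bromo-1-Ar*-undec-8-yn-1-one
Conditions: CBr4, PPh3, CH2Cl2, 0 °C
Reagents that add atoms: carbon tetrabromide, BrC(Br)(Br)Br
Why: Appel reaction, in which the primary alcohol is activated as an alkoxyphosphonium ion and displaced by bromide in an SN2 step under neutral conditions that the ketone, alkyne, allyl group and silyl ethers should tolerate.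

Step 8
Reactants: 15 11-bromo-1-Ar*-undec-8-yn-1-one
Product: 16 (R)-11-bromo-1-Ar*-undec-8-yn-1-ol
Conditions: (S)-2-methyl-CBS-oxazaborolidine (0.3 equiv), catecholborane, toluene, −78 to −40 °C
Reagents that add atoms: none
Why: Corey–Bakshi–Shibata reduction, in which the (S)-oxazaborolidine binds the ketone with the aryl group as the large substituent and delivers hydride to the face that gives the (R)-carbinol, while catecholborane at low temperature should not hydroborate the allyl group or the alkyne.

Step 9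
Reactants: 16 (R)-11-bromo-1-Ar*-undec-8-yn-1-ol
Product: 17 (R)-[(11-bromo-1-Ar*-undec-8-yn-1-yl)oxy](tert-butyl)dimethylsilane
Conditions: TBSOTf, 2,6-lutidine, CH2Cl2, −78 to 0 °C
Reagents that add atoms: tert-butyldimethylsilyl triflate, CC(C)(C)[Si](C)(C)OS(=O)(=O)C(F)(F)F
Why: O-silylation at oxygen only, so the C14 configuration is untouched, masks the benzylic hydroxyl against the borane and base of the next step.

Step 10
Reactants: 17 (R)-[(11-bromo-1-Ar*-undec-8-yn-1-yl)oxy](tert-butyl)dimethylsilane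
Product: 19 protected 22-membered cycloalkyne (ring A 1,3-bridged; ring B 1,4-bridged; C6≡C7; (R)-C14–OTBS; three aryl OTIPS), via alkylborane 18 (not isolated)
Conditions: 9-BBN (1.05 equiv B–H), THF, 0 °C to rt; then slow addition to Pd(OAc)2 (20 mol%), PCy3 (40 mol%), K3PO4·H2O (3 equiv), THF, rt to 40 °C, about 2 mM
Reagents that add atoms: none
Why: Proposed new method: 9-BBN adds across the terminal C2=C3 alkene with boron on the unhindered C3 and, being far more reactive towards a monosubstituted alkene than towards the internal C6≡C7 alkyne, gives alkylborane 18, which is fed slowly into Pd(OAc)2/PCy3/K3PO4·H2O, where zerovalent palladium inserts into the primary C4–Br bond by an SN2-type oxidative addition, the hydroxide-activated C3–B bond of the same molecule transmetalates to palladium, and reductive elimination forms the C3–C4 bond. The closest known reaction type is the intermolecular alkyl–alkyl Suzuki–Miyaura coupling of B-alkyl-9-BBN reagents with primary alkyl bromides that carry β-hydrogens under this catalyst and base, together with B-alkyl Suzuki–Miyaura macrocyclisations onto alkenyl halides; new here is the use of the alkyl–alkyl variant for ring closure. The 22-membered ring is closed end to end between two primary carbons through a macrocyclic dialkylpalladium intermediate, so no small-ring stereoelectronic rule limits it. No stereocenter is formed, and the (R)-C14 silyl ether is remote from both reacting ends and not epimerisable under these conditions. The step needs ring closure to outrun oligomerisation and β-hydride elimination: high dilution with slow addition keeps free borane scarce, the bent diaryl ether between ring A (meta) and ring B (para) turns the two arms towards each other, and the bulky electron-rich PCy3 speeds oxidative addition and slows β-hydride loss from the alkylpalladium species.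

Step 11
Reactants: 19 protected 22-membered cycloalkyne
Product: 20 protected (6Z)-cycloalkene ((R)-C14–OTBS; three aryl OTIPS)
Conditions: H2 (1 atm), Pd/CaCO3 poisoned with Pb(OAc)2, quinoline, EtOAc, rt
Reagents that add atoms: none
Why: Lindlar semi-hydrogenation delivers both hydrogens to one face of the alkyne on the poisoned palladium surface, which sets the Z geometry of C6=C7 and should stop at the alkene, the silyl ethers and arenes being inert.

Step 12
Reactants: 20 protected (6Z)-cycloalkene
Product: 21 target CNP0316989.2 ((14R,6Z)-macrocyclic diaryl ether triphenol carbinol)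
Conditions: Bu4NF, AcOH, THF, 0 °C to 40 °C
Reagents that add atoms: none
Why: Fluoride-mediated desilylation should remove the three aryl TIPS groups and the benzylic TBS group in one operation, and the acetic acid buffer keeps the medium too mild to ionise the benzylic alcohol or move the Z-alkene.

**Compound list**

1 | 4-hydroxy-3,5-dimethoxybenzonitrile | COc1cc(C#N)cc(OC)c1O | starting material
2 | (3-bromo-5-methoxyphenyl)boronic acid | COc1cc(Br)cc(c1)B(O)O | starting material
3 | 4-(3-bromo-5-methoxyphenoxy)-3,5-dimethoxybenzonitrile | COc1cc(Br)cc(c1)Oc1c(OC)cc(C#N)cc1OC | intermediate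
4 | 4-(3-bromo-5-hydroxyphenoxy)-3,5-dihydroxybenzonitrile | Oc1cc(Br)cc(c1)Oc1c(O)cc(C#N)cc1O | intermediate
5 | 4-{3-bromo-5-[(triisopropylsilyl)oxy]phenoxy}-3,5-bis[(triisopropylsilyl)oxy]benzonitrile | CC(C)[Si](C(C)C)(C(C)C)Oc1cc(Br)cc(c1)Oc1c(O[Si](C(C)C)(C(C)C)C(C)C)cc(C#N)cc1O[Si](C(C)C)(C(C)C)C(C)C | intermediate
6 | allyltributylstannane | C=CC[Sn](CCCC)(CCCC)CCCC | starting material
7 | 4-{3-allyl-5-[(triisopropylsilyl)oxy]phenoxy}-3,5-bis[(triisopropylsilyl)oxy]benzonitrile | C=CCc1cc(O[Si](C(C)C)(C(C)C)C(C)C)cc(c1)Oc1c(O[Si](C(C)C)(C(C)C)C(C)C)cc(C#N)cc1O[Si](C(C)C)(C(C)C)C(C)C | intermediate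
8 | 2-(but-3-yn-1-yloxy)oxane (racemic THP ether) | C#CCCOC1CCCCO1 | starting material
9 | 1,6-dibromohexane | BrCCCCCCBr | starting material
10 | [4-(oxan-2-yloxy)but-1-yn-1-yl]lithium (not isolated) | [Li]C#CCCOC1CCCCO1 | intermediate
11 | 2-[(10-bromodec-3-yn-1-yl)oxy]oxane | BrCCCCCCC#CCCOC1CCCCO1 | intermediate
12 | [10-(oxan-2-yloxy)dec-7-yn-1-yl]magnesium bromide (not isolated) | Br[Mg]CCCCCCC#CCCOC1CCCCO1 | intermediate
13 | N-bromomagnesio ketimine of 1-Ar*-11-(oxan-2-yloxy)undec-8-yn-1-one (not isolated) | C=CCc1cc(O[Si](C(C)C)(C(C)C)C(C)C)cc(c1)Oc1c(O[Si](C(C)C)(C(C)C)C(C)C)cc(cc1O[Si](C(C)C)(C(C)C)C(C)C)C(=N[Mg]Br)CCCCCCC#CCCOC1CCCCO1 | intermediate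
14 | 11-hydroxy-1-Ar*-undec-8-yn-1-one | C=CCc1cc(O[Si](C(C)C)(C(C)C)C(C)C)cc(c1)Oc1c(O[Si](C(C)C)(C(C)C)C(C)C)cc(cc1O[Si](C(C)C)(C(C)C)C(C)C)C(=O)CCCCCCC#CCCO | intermediate
15 | 11-bromo-1-Ar*-undec-8-yn-1-one | C=CCc1cc(O[Si](C(C)C)(C(C)C)C(C)C)cc(c1)Oc1c(O[Si](C(C)C)(C(C)C)C(C)C)cc(cc1O[Si](C(C)C)(C(C)C)C(C)C)C(=O)CCCCCCC#CCCBr | intermediate
16 | (R)-11-bromo-1-Ar*-undec-8-yn-1-ol | C=CCc1cc(O[Si](C(C)C)(C(C)C)C(C)C)cc(c1)Oc1c(O[Si](C(C)C)(C(C)C)C(C)C)cc(cc1O[Si](C(C)C)(C(C)C)C(C)C)[C@H](O)CCCCCCC#CCCBr | intermediate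
17 | (R)-[(11-bromo-1-Ar*-undec-8-yn-1-yl)oxy](tert-butyl)dimethylsilane | C=CCc1cc(O[Si](C(C)C)(C(C)C)C(C)C)cc(c1)Oc1c(O[Si](C(C)C)(C(C)C)C(C)C)cc(cc1O[Si](C(C)C)(C(C)C)C(C)C)[C@H](O[Si](C)(C)C(C)(C)C)CCCCCCC#CCCBr | intermediate
18 | B-alkyl-9-BBN from hydroboration of the allyl group of 17, boron on C3 (not isolated) | C1CC2CCCC(C1)B2CCCc1cc(O[Si](C(C)C)(C(C)C)C(C)C)cc(c1)Oc1c(O[Si](C(C)C)(C(C)C)C(C)C)cc(cc1O[Si](C(C)C)(C(C)C)C(C)C)[C@H](O[Si](C)(C)C(C)(C)C)CCCCCCC#CCCBr | intermediate
19 | protected 22-membered cycloalkyne: C3–C4 closed, C6≡C7, (R)-C14–OTBS, three aryl OTIPS | CC(C)[Si](C(C)C)(C(C)C)Oc1cc2cc(c1)Oc1c(O[Si](C(C)C)(C(C)C)C(C)C)cc(cc1O[Si](C(C)C)(C(C)C)C(C)C)[C@H](O[Si](C)(C)C(C)(C)C)CCCCCCC#CCCCCC2 | intermediate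
20 | protected (6Z)-cycloalkene: (R)-C14–OTBS, three aryl OTIPS | CC(C)[Si](C(C)C)(C(C)C)Oc1cc2cc(c1)Oc1c(O[Si](C(C)C)(C(C)C)C(C)C)cc(cc1O[Si](C(C)C)(C(C)C)C(C)C)[C@H](O[Si](C)(C)C(C)(C)C)CCCCCC/C=C\CCCCC2 | intermediate
21 | CNP0316989.2, (14R,6Z)-macrocyclic diaryl ether with three phenols and the benzylic alcohol | Oc1cc2cc(c1)Oc1c(O)cc(cc1O)[C@H](O)CCCCCC/C=C\CCCCC2 | target

**Step count**

Total steps: 12. Longest linear sequence: 11 steps (steps 1–4 and 6–12); the chain branch (step 5) joins at step 6.

**Steps most likely to fail**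

Step 10 (the step labelled as a proposed new method). Intermolecular boron-to-palladium transfer (oligomerisation) and β-hydride elimination from the homopropargylic alkylpalladium intermediate may outpace the ring-closing transmetalation, and residual borane may add to the alkyne during the slow addition. The fallback uses known chemistry, sets out from 17 and comes back at 19. Displacement of the bromide of 17 with PhSO2Na in DMF at 50 °C should give the homopropargylic phenyl sulfone F1. Hydroboration of its allyl group with 9-BBN and oxidation with NaBO3·4H2O should give the primary alcohol F2, and I2/PPh3/imidazole the primary iodide F3. Slow addition of F3 to KN(SiMe3)2 in THF at high dilution should close the same C3–C4 bond by intramolecular SN2 alkylation of the α-sulfonyl carbanion, an established way to close large rings, giving the macrocyclic sulfone F4 as C4 epimers. Reductive desulfonylation with SmI2/HMPA in THF then returns to 19.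

Step 1. Ligand exchange and C–O bond formation at copper may be slow for the hindered, electron-poor phenoxide, so that protodeboronation and homocoupling of the boronic acid consume 2. The fallback sets out from 1 and comes back at 3. The diaryliodonium salt (3-bromo-5-methoxyphenyl)(2,4,6-trimethoxyphenyl)iodonium tosylate F5 would be made in one pot from 1-bromo-3-iodo-5-methoxybenzene (mCPBA, TsOH·H2O, then 1,3,5-trimethoxybenzene). It should arylate the potassium phenoxide of 1 (KOt-Bu, toluene, rt to 50 °C) by metal-free ligand coupling at trivalent iodine. The electron-rich trimethoxyphenyl group stays on iodine, and ortho substituents on the phenol are well tolerated in this reaction class.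

Step 6. Addition of the Grignard reagent to the nitrile may stay incomplete, and the heating needed to force it may erode the aryl silyl ethers or isomerise the allyl group. The fallback sets out from 7 and comes back at 14. Reduction of 7 with i-Bu2AlH (toluene, −78 °C, acidic work-up) should give the aldehyde F6, to which Grignard reagent 12 adds rapidly at −78 °C to give the racemic carbinol F7. Dess–Martin oxidation should give the THP-protected ketone F8, and methanolysis of the acetal with PPTS in MeOH at 40 °C returns to 14.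

**Further compounds**

F1 | step 10 | (R)-sulfone: 17 with C4–Br replaced by C4–SO2Ph | C=CCc1cc(O[Si](C(C)C)(C(C)C)C(C)C)cc(c1)Oc1c(O[Si](C(C)C)(C(C)C)C(C)C)cc(cc1O[Si](C(C)C)(C(C)C)C(C)C)[C@H](O[Si](C)(C)C(C)(C)C)CCCCCCC#CCCS(=O)(=O)c1ccccc1
F2 | step 10 | (R)-sulfone alcohol: F1 with the allyl group converted to 3-hydroxypropyl | OCCCc1cc(O[Si](C(C)C)(C(C)C)C(C)C)cc(c1)Oc1c(O[Si](C(C)C)(C(C)C)C(C)C)cc(cc1O[Si](C(C)C)(C(C)C)C(C)C)[C@H](O[Si](C)(C)C(C)(C)C)CCCCCCC#CCCS(=O)(=O)c1ccccc1
F3 | step 10 | (R)-sulfone iodide: F2 with OH replaced by I at C3 | ICCCc1cc(O[Si](C(C)C)(C(C)C)C(C)C)cc(c1)Oc1c(O[Si](C(C)C)(C(C)C)C(C)C)cc(cc1O[Si](C(C)C)(C(C)C)C(C)C)[C@H](O[Si](C)(C)C(C)(C)C)CCCCCCC#CCCS(=O)(=O)c1ccccc1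
F4 | step 10 | macrocyclic sulfone: 19 carrying SO2Ph on C4 (C4 epimers, C14 R) | CC(C)[Si](C(C)C)(C(C)C)Oc1cc2cc(c1)Oc1c(O[Si](C(C)C)(C(C)C)C(C)C)cc(cc1O[Si](C(C)C)(C(C)C)C(C)C)[C@H](O[Si](C)(C)C(C)(C)C)CCCCCCC#CCC(S(=O)(=O)c1ccccc1)CCC2
F5 | step 1 | (3-bromo-5-methoxyphenyl)(2,4,6-trimethoxyphenyl)iodonium tosylate | COc1cc(Br)cc(c1)[I+]c1c(OC)cc(OC)cc1OC.Cc1ccc(cc1)S(=O)(=O)[O-]
F6 | step 6 | 4-{3-allyl-5-[(triisopropylsilyl)oxy]phenoxy}-3,5-bis[(triisopropylsilyl)oxy]benzaldehyde | C=CCc1cc(O[Si](C(C)C)(C(C)C)C(C)C)cc(c1)Oc1c(O[Si](C(C)C)(C(C)C)C(C)C)cc(C=O)cc1O[Si](C(C)C)(C(C)C)C(C)C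
F7 | step 6 | racemic 1-Ar*-11-(oxan-2-yloxy)undec-8-yn-1-ol | C=CCc1cc(O[Si](C(C)C)(C(C)C)C(C)C)cc(c1)Oc1c(O[Si](C(C)C)(C(C)C)C(C)C)cc(cc1O[Si](C(C)C)(C(C)C)C(C)C)C(O)CCCCCCC#CCCOC1CCCCO1
F8 | step 6 | 1-Ar*-11-(oxan-2-yloxy)undec-8-yn-1-one | C=CCc1cc(O[Si](C(C)C)(C(C)C)C(C)C)cc(c1)Oc1c(O[Si](C(C)C)(C(C)C)C(C)C)cc(cc1O[Si](C(C)C)(C(C)C)C(C)C)C(=O)CCCCCCC#CCCOC1CCCCO1
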